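At the last reading of the oak run, 6.00 d, the flask holds 17.2% intermediate and 50.8% target. Oak has the charge of summer and is read at the time of summer, so the summer answer can be taken from that reading, give or take 1 percentage point. What remains is to choose the next run from the set-ups below, and the choice turns on how much intermediate each holds when it is read.

| flask | starting material | partner | protic impurity | free catalyst | second catalyst | remark | time |
|---|---|---|---|---|---|---|---|
| oak | 0.20 M | 0.14 M | 0.040 M | 10 mM | 15 mM | run made earlier |  |
| ash | 0.10 M | 0.14 M | 0.040 M | 10 mM | 15 mM | run made earlier |  |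
| cedar | 0.15 M | 0.14 M | 0.040 M | 10 mM | 15 mM | run made earlier |  |
| larch | 0.20 M | 0.28 M | 0.040 M | 10 mM | 15 mM | run made earlier |  |
| midnight | 0.20 M | 0.140 M | 0.0400 M | 10 mM | 15 mM | one stirred flow tank at steady state, fed with the mixture as stated, mean residence time 6.0 d |  |
| summer | 0.20 M | 0.140 M | 0.0400 M | 10 mM | 15 mM | a closed flask charged with all of it at once and left for 6.0 d | 6.0 d |
| noon | 0.20 M (fed, over 3.00 d) | 0.140 M | 0.0400 M | 10 mM | 15 mM | all but starting material at the start; starting material goes in evenly over 3.00 d, the run ends at 6.0 d | 6.0 d |
| dusk | 0.20 M | 0.140 M (fed, over 3.00 d) | 0.0400 M | 10 mM | 15 mM | all but partner at the start; partner goes in evenly over 3.00 d, the run ends at 6.0 d | 6.0 d |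

| run | time / d | intermediate / % | target / % |
|---|---|---|---|
| oak | 0.833 | 28.6 | 19.3 |
| oak | 1.67 | 25.5 | 33.0 |
| oak | 2.50 | 21.6 | 38.4 |
| oak | 3.00 | 19.1 | 39.4 |
| oak | 4.00 | 19.5 | 45.7 |
| oak | 5.00 | 17.1 | 47.6 |
| oak | 6.00 | 17.2 | 50.8 |
| ash | 0.208 | 25.5 | 5.3 |
| ash | 0.500 | 28.2 | 11.7 |
| ash | 1.04 | 24.2 | 23.6 |
| ash | 1.67 | 21.6 | 34.4 |
| ash | 2.00 | 20.2 | 39.9 |
| ash | 3.00 | 17.1 | 49.7 |
| ash | 4.00 | 15.1 | 55.4 |
| cedar | 0.208 | 25.0 | 4.6 |
| cedar | 0.500 | 28.4 | 13.2 |
| cedar | 1.04 | 25.9 | 24.2 |
| cedar | 1.67 | 22.3 | 35.3 |
| cedar | 2.00 | 21.4 | 35.2 |
| cedar | 3.00 | 18.5 | 46.4 |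
| cedar | 4.00 | 18.2 | 52.4 |
| larch | 0.625 | 21.5 | 25.8 |
| larch | 1.25 | 16.3 | 45.1 |
| larch | 2.00 | 12.9 | 58.3 |
| larch | 3.00 | 10.1 | 68.7 |
| larch | 4.00 | 8.4 | 75.1 |

(readings scatter by 1 percentage point)

- the set-up with the highest amount of intermediate at the outlet or at the end, in percent of the starting material put in ("none" if the first two lie within 2 percentage points) (midnight / summer / noon / dusk / none)
- amount of intermediate at the outlet or at the end, in percent of the starting material put in, midnight
- amount of intermediate at the outlet or at the end, in percent of the starting material put in, summer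
- amount of intermediate at the outlet or at the end, in percent of the starting material put in, noon
- amount of intermediate at the outlet or at the end, in percent of the starting material put in, dusk

- a species is counted by the starting material in it: one self-condensation product counts as two
- the stated concentrations are those of everything mixed, before any reaction; amounts are the same in each set-up
- steps under discussion: starting material + free catalyst <-> free catalyst + intermediate; partner + second catalyst + intermediate -> second catalyst + target; 2 starting material -> self-condensation product; partner + protic impurity -> quenched reagent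
- the feed brings no volume worth counting
- the earlier runs were made in a closed, stirred flask

The pool share, the intermediate divided by the charged starting material less the target, reads 0.350 at the end of oak. It is a rapid pre-equilibrium put into one figure. In ash the intermediate stands at 28.2% by 0.500 d, far earlier than the 6.0 d of a run, so the exchange can be taken to keep pace with the slow formation of target. The share reads 0.339 at the end of ash, with half the starting material of oak, and 0.337 at the end of larch, with twice its partner.

My own reckoning therefore spares the exchange step, but the target of midnight, noon and dusk, which no run reads, still has to come from integrating the rates. Once the feed is in, or in the steady tank, the intermediate is taken as the share times the pool, so at one share the set-up making the least target holds the most intermediate. A lead of 2 points in intermediate then asks for a lead of 5.7 points in target, and a change of set-up is worth making for no less.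

The forecast takes the same line, “intermediate ≈ 0.35 × the unconverted pool”. It gives 20.2% for midnight (18.8% to 21.8%), 17.2% for summer (16.3% to 18.1%), 18.5% for noon (17% to 20%) and 18% for dusk (16.6% to 19.4%). Its answer is none, with midnight ahead of noon by 1.7 points, which it calls borderline.

The flasks give 20.3% for midnight, 17.7% for summer, 19.8% for noon and 18.6% for dusk, so the answer is none.

    starting material + free catalyst ⇌ free catalyst + intermediate (K = 0.560, k = 11.0 M⁻¹ h⁻¹)
    partner + second catalyst + intermediate → second catalyst + target (k = 23.0 M⁻² h⁻¹)
    2 starting material → self-condensation product (k = 9.30 × 10⁻⁵ M⁻¹ h⁻¹)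
    partner + protic impurity → quenched reagent (k = 0.210 M⁻¹ h⁻¹)

Midnight ends with 39.6% target and noon with 44.0%, a difference of 4.4 points, less than the 5.7 points that the margin asks, and their intermediate differs by 0.50 points. In dusk, the target of 47.4% leaves a pool that the share of 0.350 turns into 18.4% intermediate, and the dusk flask holds 18.6%.

The numbers in the tables stem from a simulated flask with made-up constants.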